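The route cuts the lone CH2 bridge between C7 of the isochromene quinone methide (rings A and B) and C7' of the isochroman-1-one (rings C and D). C7 is the alpha carbon of a vinylogous acid (6-OH, 8-C=O). C7' is the only free aromatic CH, flanked by 6'-OH and 8'-OH. One operation joins three components without protecting groups. Formaldehyde condenses with decarboxycitrinin, and the transient 7-methylene-6,8-dione is captured at its CH2 carbon by C7' of the dihydroisocoumarin, giving the target directly. Both precursors carry the same (3R,4S)-3,4,5-trimethyl array. The quinone methide comes from one chiral triol, and the lactone comes from the quinone methide by oxidation.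

Key step: step 9

Assumption: the quinone methide half is written as the 6-hydroxy-8-oxo tautomer of the target SMILES (it equilibrates with the 8-hydroxy-6-oxo form), isochromene numbering is used with primes for the lactone half, and (2S,3S)-2,3-dimethyloxirane is bought as the single enantiomer.

Step 1
Reactants: 1 1-bromo-3,5-dimethoxybenzene
Product: 3 2-bromo-4,6-dimethoxybenzaldehyde, via iminium chloride 2 (not isolated)
Conditions: POCl3, DMF, 0 to 90 °C; then ice-water
Reagents that add atoms: DMF CN(C)C=O; water O
Why: Vilsmeier-Haack formylation, in which the chloroiminium ion should attack the ring carbon beside bromine (para to one methoxy group, ortho to the other) rather than the more crowded carbon between the two methoxy groups, and water then hydrolyses 2 to the aldehyde.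

Step 2
Reactants: 3 2-bromo-4,6-dimethoxybenzaldehyde
Product: 4 1-bromo-3,5-dimethoxy-2-methylbenzene
Conditions: Et3SiH, CF3CO2H, CH2Cl2, 0 °C to rt
Reagents that add atoms: none
Why: Ionic hydrogenation, in which the protonated and strongly donor-stabilized aryl aldehyde accepts hydride from Et3SiH twice, taking CHO down to CH3 without touching the aryl bromide.

Step 3
Reactants: 4 1-bromo-3,5-dimethoxy-2-methylbenzene; 5 (2S,3S)-2,3-dimethyloxirane
Product: 7 (2S,3S)-3-(3,5-dimethoxy-2-methylphenyl)butan-2-ol, via aryllithium 6 (not isolated)
Conditions: n-BuLi, THF, -78 °C; then 5, BF3·OEt2, -78 °C; then H2O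
Reagents that add atoms: none
Why: Bromine-lithium exchange followed by BF3-assisted SN2 opening of the epoxide, which inverts the attacked carbon and leaves the carbinol carbon untouched, and because the two carbons of the C2-symmetric epoxide are equivalent a single (2S,3S) isomer should result.

Step 4
Reactants: 7 (2S,3S)-3-(3,5-dimethoxy-2-methylphenyl)butan-2-ol
Product: 8 (2R,3S)-3-(3,5-dimethoxy-2-methylphenyl)butan-2-yl 4-nitrobenzoate
Conditions: 4-O2NC6H4CO2H, PPh3, DIAD, THF, 0 °C to rt
Reagents that add atoms: 4-nitrobenzoic acid O=C(O)c1ccc([N+](=O)[O-])cc1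
Why: Mitsunobu reaction in its 4-nitrobenzoic acid variant for hindered secondary alcohols, in which the carboxylate displaces the activated oxygen by SN2 with inversion at C2 and so sets the (2R,3S) array of both halves of the target, aryl participation being weak because both methoxy groups are meta to the ipso carbon.

Step 5
Reactants: 8 (2R,3S)-3-(3,5-dimethoxy-2-methylphenyl)butan-2-yl 4-nitrobenzoate
Product: 9 (2R,3S)-3-(3,5-dihydroxy-2-methylphenyl)butan-2-yl 4-nitrobenzoate
Conditions: BBr3, CH2Cl2, -78 to 0 °C; then H2O
Reagents that add atoms: none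
Why: Lewis acid ether cleavage, in which BBr3 removes both aryl O-methyl groups by bromide attack on the methyl carbons while the electron-poor 4-nitrobenzoate shields the secondary carbinol from substitution, so both stereocentres are kept.

Step 6
Reactants: 9 (2R,3S)-3-(3,5-dihydroxy-2-methylphenyl)butan-2-yl 4-nitrobenzoate
Product: 10 5-[(2S,3R)-3-hydroxybutan-2-yl]-4-methylbenzene-1,3-diol
Conditions: LiOH, THF/H2O, rt, argon; then 1 M HCl
Reagents that add atoms: none
Why: Saponification by acyl-oxygen cleavage, which frees the carbinol without touching its C-O bond and therefore with retention.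

Step 7
Reactants: 10 5-[(2S,3R)-3-hydroxybutan-2-yl]-4-methylbenzene-1,3-diol
Product: 12 decarboxycitrinin [(3R,4S)-6-hydroxy-3,4,5-trimethyl-3,4-dihydroisochromen-8-one], via 1-ethoxyisochromane 11 (not isolated)
Conditions: HC(OEt)3 (excess), CF3CO2H, CH2Cl2, 0 °C to rt; then evaporation, wash with water
Reagents that add atoms: triethyl orthoformate CCOC(OCC)OCC
Why: Tethered formylation of the oxa-Pictet-Spengler type, in which alcohol exchange on the orthoformate and ionization give a dialkoxycarbenium ion that can reach only the ring carbon ortho to the side chain (six-membered ring, para to one OH and ortho to the other), and acid-induced loss of ethanol from 11 gives an isochromenylium ion that resists further electrophilic attack and collapses to quinone methide 12 when the acid is removed.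

Step 8
Reactants: 12 decarboxycitrinin (part of the material)
Product: 14 (3R,4S)-6,8-dihydroxy-3,4,5-trimethylisochroman-1-one, via lactol 13 (not isolated)
Conditions: DDQ (1 equiv), 1,4-dioxane/H2O, 0 °C to rt
Reagents that add atoms: water O
Why: Water adds reversibly to the electrophilic C1 of 12, and in lactol 13 the acetal-type C1-H bond lies para to 6-OH and ortho to 8-OH, so DDQ should remove it as hydride to give the lactone, the reaction type being the DDQ oxidation of electron-rich benzylidene acetals to esters and of 4-hydroxybenzylic alcohols to carbonyl compounds, after which the new lactone carbonyl deactivates 14 towards further oxidation.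

Step 9
Reactants: 12 decarboxycitrinin; 14 (3R,4S)-6,8-dihydroxy-3,4,5-trimethylisochroman-1-one; 15 formaldehyde
Product: 17 dicitrinone G, via 7-methylene-6,8-dione 16 (not isolated)
Conditions: 15 (37% aq., 1.1 equiv), 14 (1.5 equiv), NaOAc, AcOH, THF, 40 °C; 12 added slowly
Reagents that add atoms: none
Why: Formaldehyde 15 condenses at C7 of 12, the alpha carbon of the vinylogous acid (aldol addition and loss of water, a Knoevenagel condensation), to give the cross-conjugated 7-methylene-6,8-dione 16, an unhindered acceptor of the ortho-quinone methide type. C7' of 14 attacks the exocyclic CH2 carbon of 16 in a Friedel-Crafts-type Michael addition, and two proton shifts restore the resorcinol ring and the 6-hydroxy-8-oxo quinone methide, so both bonds of the bridge arise in one flask and 17 is formed directly. The closest known reaction type is the three-component Knoevenagel/Michael coupling of a cyclic 1,3-dicarbonyl compound, an aldehyde and an acylated polyphenol, as used for methylene- and alkylidene-bridged acylphloroglucinols. No ring is closed and no stereocentre is formed, and the four existing centres lie away from the reacting atoms and are not affected by the acetate buffer. The step needs cross-coupling instead of homo-coupling: only 12 should condense with formaldehyde at 40 °C because the lactone carbonyl deactivates 14 towards this weak electrophile, slow addition of 12 to an excess of 14 keeps 12 scarce while 16 is formed, and any adduct of 16 with 12 can revert by retro-Michael cleavage whereas rearomatization makes capture by 14 irreversible. Site selectivity within 14 is fixed by the substrate, since C7' is its only unsubstituted ring carbon and is activated by both flanking hydroxyl groups, while O-attack is reversible.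

Compound list
1 | 1-bromo-3,5-dimethoxybenzene | COc1cc(Br)cc(OC)c1 | starting material
2 | N-[(2-bromo-4,6-dimethoxyphenyl)methylidene]-N-methylmethanaminium chloride | C[N+](C)=Cc1c(Br)cc(OC)cc1OC.[Cl-] | intermediate
3 | 2-bromo-4,6-dimethoxybenzaldehyde | O=Cc1c(Br)cc(OC)cc1OC | intermediate
4 | 1-bromo-3,5-dimethoxy-2-methylbenzene | Cc1c(Br)cc(OC)cc1OC | intermediate
5 | (2S,3S)-2,3-dimethyloxirane | C[C@@H]1O[C@H]1C | starting material
6 | (3,5-dimethoxy-2-methylphenyl)lithium | [Li]c1cc(OC)cc(OC)c1C | intermediate
7 | (2S,3S)-3-(3,5-dimethoxy-2-methylphenyl)butan-2-ol | O[C@@H](C)[C@H](c1cc(OC)cc(OC)c1C)C | intermediate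
8 | (2R,3S)-3-(3,5-dimethoxy-2-methylphenyl)butan-2-yl 4-nitrobenzoate | O=C(O[C@H](C)[C@H](c1cc(OC)cc(OC)c1C)C)c1ccc([N+](=O)[O-])cc1 | intermediate
9 | (2R,3S)-3-(3,5-dihydroxy-2-methylphenyl)butan-2-yl 4-nitrobenzoate | O=C(O[C@H](C)[C@H](c1cc(O)cc(O)c1C)C)c1ccc([N+](=O)[O-])cc1 | intermediate
10 | 5-[(2S,3R)-3-hydroxybutan-2-yl]-4-methylbenzene-1,3-diol | O[C@H](C)[C@H](c1cc(O)cc(O)c1C)C | intermediate
11 | (3R,4S)-1-ethoxy-3,4,5-trimethylisochromane-6,8-diol (C1 epimers) | c1c(O)c(C)c2c(c1O)C(OCC)O[C@H](C)[C@H]2C | intermediate
12 | decarboxycitrinin, (3R,4S)-6-hydroxy-3,4,5-trimethyl-3,4-dihydroisochromen-8-one | CC1=C2C(=CO[C@H](C)[C@H]2C)C(=O)C=C1O | intermediate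
13 | (3R,4S)-3,4,5-trimethylisochromane-1,6,8-triol (C1 epimers) | c1c(O)c(C)c2c(c1O)C(O)O[C@H](C)[C@H]2C | intermediate
14 | (3R,4S)-6,8-dihydroxy-3,4,5-trimethylisochroman-1-one | c1c(O)c(C)c2c(c1O)C(=O)O[C@H](C)[C@H]2C | intermediate
15 | formaldehyde | C=O | starting material
16 | (3R,4S)-3,4,5-trimethyl-7-methylidene-3,4-dihydroisochromene-6,8-dione | CC1=C2C(=CO[C@H](C)[C@H]2C)C(=O)C(=C)C1=O | intermediate
17 | dicitrinone G | CC1=C2C(=CO[C@H](C)[C@H]2C)C(=O)C(Cc2c(O)c(C)c3c(c2O)C(=O)O[C@H](C)[C@H]3C)=C1O | target

Total step count: 9. Longest linear sequence: 9 steps (1 to 17). Compound 14 is drawn from 12, so the two halves part at 12 and meet again in step 9.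

Steps most likely to fail

Step 9. Cross-coupling may be eroded in three ways: self-capture of 16 by 12, attack of 14 at the electrophilic C1 of the quinone methide, or slow hydroxymethylation of 14. The fallback sets out from 12 and comes back at 17. The one-carbon unit is installed on 12 alone, before 14 is present. Aminomethylation of 12 with dimethyl(methylidene)ammonium iodide in CH2Cl2 (Mannich reaction) should give the Mannich base (3R,4S)-7-[(dimethylamino)methyl]-6-hydroxy-3,4,5-trimethyl-3,4-dihydroisochromen-8-one F1, which is freed from 12 and from formaldehyde. Warming it with 14 in 1,4-dioxane releases 16 by elimination of the amine. In that medium 14 is the only carbon nucleophile, so the same CH2-C7' bond forms and gives 17.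

Step 8. DDQ may also oxidize the 5-methyl group, or it may be consumed by adduct formation with the nucleophilic enol carbon C7 of 12. The fallback sets out from 8 and comes back at 14. The lactone carbonyl is brought in by carboxylation of a protected arene instead of by oxidation of a free phenol.
- Saponification (LiOH, THF/H2O) should give (2R,3S)-3-(3,5-dimethoxy-2-methylphenyl)butan-2-ol F2.
- NBS in MeCN should brominate the ring carbon ortho to the side chain (para to the 3-methoxy group) to give (2R,3S)-3-(2-bromo-3,5-dimethoxy-6-methylphenyl)butan-2-ol F3.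
- Bromine-lithium exchange and carboxylation (n-BuLi, 2 equiv, THF, -78 °C, then CO2) should give 2-[(2S,3R)-3-hydroxybutan-2-yl]-4,6-dimethoxy-3-methylbenzoic acid F4.
- This acid closes with TsOH in toluene, with retention at the carbinol, to (3R,4S)-6,8-dimethoxy-3,4,5-trimethylisochroman-1-one F5.
- BBr3 in CH2Cl2 then cleaves both methyl ethers to give 14.

Step 7. Three processes may lower the return. The isochromenylium ion may be captured by unreacted 10 (dimer formation). Intermolecular formylation may occur between the two hydroxyl groups. The product may be lost on isolation through hydration and deformylation. The fallback sets out from 8 and comes back at 12. The formyl carbon is placed on the protected arene first, and the ring is closed last.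
- Rieche formylation (Cl2CHOMe, TiCl4, CH2Cl2, -78 to 0 °C) should go para to the 3-methoxy group and give (2R,3S)-3-(2-formyl-3,5-dimethoxy-6-methylphenyl)butan-2-yl 4-nitrobenzoate F6.
- BBr3 in CH2Cl2 should give (2R,3S)-3-(2-formyl-3,5-dihydroxy-6-methylphenyl)butan-2-yl 4-nitrobenzoate F7.
- Saponification (LiOH) and acidification let the freed carbinol close on the aldehyde to lactol 13, which loses water to give 12.

Further compounds
F1 | step 9 | (3R,4S)-7-[(dimethylamino)methyl]-6-hydroxy-3,4,5-trimethyl-3,4-dihydroisochromen-8-one | CC1=C2C(=CO[C@H](C)[C@H]2C)C(=O)C(CN(C)C)=C1O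
F2 | step 8 | (2R,3S)-3-(3,5-dimethoxy-2-methylphenyl)butan-2-ol | O[C@H](C)[C@H](c1cc(OC)cc(OC)c1C)C
F3 | step 8 | (2R,3S)-3-(2-bromo-3,5-dimethoxy-6-methylphenyl)butan-2-ol | O[C@H](C)[C@H](c1c(Br)c(OC)cc(OC)c1C)C
F4 | step 8 | 2-[(2S,3R)-3-hydroxybutan-2-yl]-4,6-dimethoxy-3-methylbenzoic acid | O[C@H](C)[C@H](c1c(C(=O)O)c(OC)cc(OC)c1C)C
F5 | step 8 | (3R,4S)-6,8-dimethoxy-3,4,5-trimethylisochroman-1-one | c1c(OC)c(C)c2c(c1OC)C(=O)O[C@H](C)[C@H]2C
F6 | step 7 | (2R,3S)-3-(2-formyl-3,5-dimethoxy-6-methylphenyl)butan-2-yl 4-nitrobenzoate | O=C(O[C@H](C)[C@H](c1c(C=O)c(OC)cc(OC)c1C)C)c1ccc([N+](=O)[O-])cc1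
F7 | step 7 | (2R,3S)-3-(2-formyl-3,5-dihydroxy-6-methylphenyl)butan-2-yl 4-nitrobenzoate | O=C(O[C@H](C)[C@H](c1c(C=O)c(O)cc(O)c1C)C)c1ccc([N+](=O)[O-])cc1
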